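**Retrosynthetic overview** (labdane numbering: ring A = C-1 to C-5 and C-10; ring B = C-5 to C-10; side chain from C-11)

1. Target ⇐ bis-MOM ether 26 ⇐ 3-furyl compound 23 (furan photooxygenation, then borohydride) ⇐ Z-selective Wittig union of decalin ketone 15 with the ylide from phosphonium salt 21 (made from ethyl 3-(furan-3-yl)-3-oxopropanoate by asymmetric hydrogenation).
2. 15 ⇐ amide 14 ⇐ diene amide 13, whose C5=C6 olefin is reduced by radical hydrogen-atom transfer so that H-5 enters trans to the C-10 methyl; 13 ⇐ Eschenmoser–Claisen rearrangement of dienol 12, which creates the tetrasubstituted C8=C9 olefin and the C11–C12 bond.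
3. 12 ⇐ ring-closing metathesis of triene 11, joining C-5 to C-6 and closing ring B (ring A first, ring B second, butenolide last); 11 ⇐ 2,2,6-trimethylcyclohexanone by Pd-catalysed enantioselective allylation (sets C-10) and carbonyl methylenation.
4. Enabling feature: C-5 lies between two fully substituted carbons (C-4 with two methyls, C-10 with methyl and side chain). The ring-A ketone therefore cannot enolise and C-5 can be trigonal only outside ring A; as an exocyclic methylidene it becomes a metathesis partner whose extra carbon leaves as ethylene. In the resulting C5=C6 olefin only C-6 bears hydrogen, so radical hydrogenation must place the radical on C-5.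

Key step: step 9

Assumption: (R)-t-Bu-PHOX is taken to give (R)-4, following the usual sense of this allylation for 2-alkylcyclohexanone enol carbonates; the mirror-image ligand would be used otherwise.
Assumption: RuCl2[(S)-BINAP] is taken to give the (R)-carbinol 17, the usual sense for aryl β-keto esters.

**Decalin fragment**

Step 1
Reactants: 1 2,2,6-trimethylcyclohexanone
Product: 3 allyl 2,6,6-trimethylcyclohex-1-enyl carbonate, via lithium enolate 2 (not isolated)
Conditions: LiHMDS, TMEDA, THF, −78 to 0 °C; then allyl chloroformate, −78 °C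
Reagents that add atoms: allyl chloroformate, C=CCOC(Cl)=O
Why: Only one α-position carries hydrogen, so a single enolate forms, and it is O-acylated by the chloroformate (enol carbonate formation) because C-acylation at the fully substituted carbon is sterically disfavoured.

Step 2
Reactants: 3 allyl enol carbonate
Product: 4 (2R)-2-allyl-2,6,6-trimethylcyclohexanone
Conditions: Pd2(dba)3 (cat.), (R)-t-Bu-PHOX (cat.), THF, 25 °C
Reagents that add atoms: none
Why: Decarboxylative Tsuji allylation, in which ionisation and loss of CO2 give a Pd π-allyl/enolate pair that recombines at carbon inside the chiral ligand pocket, so the quaternary stereocentre (C-10) is set by the ligand, the stereocentre of racemic 1 having been erased in the achiral enol carbonate.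

Step 3
Reactants: 4 allyl ketone
Product: 5 (1R)-1-allyl-1,3,3-trimethyl-2-methylidenecyclohexane
Conditions: Tebbe reagent Cp2Ti(μ-Cl)(μ-CH2)AlMe2, pyridine (cat.), THF/toluene, −40 °C to rt
Reagents that add atoms: Tebbe reagent, C[Al-]1(C)C[Ti]([Cl+]1)(C2C=CC=C2)C3C=CC=C3
Why: Tebbe methylenation works on non-enolisable, doubly α-quaternary ketones that resist Wittig reagents, and it leaves the vinyl group and the stereocentre untouched.

Step 4
Reactants: 5 diene
Product: 7 2-[(1R)-1,3,3-trimethyl-2-methylidenecyclohexyl]acetaldehyde, via vicinal diol 6 (not isolated)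
Conditions: OsO4 (cat.), NaIO4, 2,6-lutidine, dioxane/H2O, rt
Reagents that add atoms: sodium periodate (oxygen source by way of catalytic OsO4), [Na+].[O-]I(=O)(=O)=O
Why: Lemieux–Johnson cleavage, in which OsO4 should dihydroxylate the exposed monosubstituted olefin much faster than the methylidene buried between two quaternary carbons, and periodate cleaves the diol without touching the stereocentre.

Step 5
Reactants: 7 aldehyde
Product: 8 2-[(1S)-1,3,3-trimethyl-2-methylidenecyclohexyl]prop-2-enal
Conditions: 37% aq. CH2O, pyrrolidine (cat.), EtCO2H (cat.), i-PrOH, 45 °C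
Reagents that add atoms: formaldehyde, C=O
Why: Amine-catalysed Mannich condensation/elimination (α-methylenation of an aldehyde) can only occur at the single α-CH2 group, which places the future C-11 on C-9 regiospecifically.

Step 6
Reactants: 8 enal
Product: 9 3-[(1S)-1,3,3-trimethyl-2-methylidenecyclohexyl]but-3-en-2-ol (both carbinol epimers)
Conditions: MeMgBr, THF, −78 °C; then H2O
Reagents that add atoms: methylmagnesium bromide, C[Mg]Br
Why: Grignard 1,2-addition to the enal is fast at low temperature, and the uncontrolled carbinol centre is removed by oxidation in the next step.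

Step 7
Reactants: 9 allylic alcohol
Product: 10 3-[(1S)-1,3,3-trimethyl-2-methylidenecyclohexyl]but-3-en-2-one
Conditions: MnO2, CH2Cl2, rt
Reagents that add atoms: none
Why: MnO2 oxidises the allylic alcohol selectively to the enone and leaves the olefins alone (allylic alcohol oxidation).

Step 8
Reactants: 10 methyl enone
Product: 11 3-methyl-2-[(1S)-1,3,3-trimethyl-2-methylidenecyclohexyl]hexa-1,5-dien-3-ol (both carbinol epimers)
Conditions: allylMgBr, THF, −78 °C; then H2O
Reagents that add atoms: allylmagnesium bromide, C=CC[Mg]Br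
Why: Allyl Grignard reagents add in the 1,2-sense to enones, giving the tertiary carbinol that carries the future C-8 methyl and the C-7/C-6 vinyl arm, and its uncontrolled configuration is erased in step 10.

Step 9
Reactants: 11 triene carbinol
Product: 12 (8aS)-2,5,5,8a-tetramethyl-1-methylidene-1,2,3,5,6,7,8,8a-octahydronaphthalen-2-ol (both carbinol epimers)
Conditions: RuCl2(H2IMes)(=CH-C6H4-2-O-i-Pr) (second-generation Hoveyda–Grubbs catalyst, cat.), toluene, high dilution, 80 °C, Ar purge
Reagents that add atoms: none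
Why: Ring-closing olefin metathesis: the ruthenium alkylidene forms at the monosubstituted vinyl terminus (C-6), adds [2+2] across the exocyclic C5=CH2 bond and cycloreverts to the endocyclic C5=C6 olefin, the methylidene carbon and the vinyl terminus leaving together as ethylene. The closest known reaction type is metathetic closure of trisubstituted ring-fusion cyclohexenes from 2-alkenyl-methylidenecycloalkanes with second-generation ruthenium catalysts. Ring B closes as a six-membered ring in the only feasible mode, since pairing the vinyl group with the C-9 methylidene, or the two methylidenes with each other, would give four- or three-membered rings. No stereocentre is created: C-10 is untouched, both carbinol epimers of 11 cyclise and are merged in step 10, and C-5 is deliberately left trigonal so that it is set in step 11 by hydrogen delivery and not by C–C bond formation, which at a C-5 radical or anion would be expected to occur anti to the axial methyls and give the cis ring fusion. The step needs ring closure to outrun oligomerisation and must tolerate the free tertiary alcohol; high dilution, removal of ethylene and the hydroxyl tolerance of ruthenium carbenes should secure this, and the metallacycle can form on the face of the methylidene away from the axial methyl groups.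

Step 10
Reactants: 12 bicyclic dienol
Product: 13 N,N-dimethyl-3-[(8aR)-2,5,5,8a-tetramethyl-3,5,6,7,8,8a-hexahydronaphthalen-1-yl]propanamide
Conditions: MeC(OMe)2NMe2, xylenes, 140 °C
Reagents that add atoms: N,N-dimethylacetamide dimethyl acetal, COC(C)(OC)N(C)C
Why: Eschenmoser–Claisen rearrangement, in which exchange of the tertiary allylic alcohol into the ketene N,O-acetal and a suprafacial [3,3] shift form the tetrasubstituted C8=C9 olefin and the C11–C12 bond, so both carbinol epimers converge and no new stereocentre arises.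

Step 11
Reactants: 13 diene amide
Product: 14 N,N-dimethyl-3-[(4aS,8aS)-2,5,5,8a-tetramethyl-3,4,4a,5,6,7,8,8a-octahydronaphthalen-1-yl]propanamide
Conditions: Mn(dpm)3 (cat.), PhSiH3, t-BuOOH, i-PrOH, rt
Reagents that add atoms: none
Why: Mukaiyama-type hydrogen-atom-transfer hydrogenation, in which the manganese hydride delivers H• to C-6 (the only hydrogen-bearing end of the trisubstituted olefin) and the tertiary C-5 radical is quenched on the face opposite the axial methyls at C-4 and C-10, giving the trans ring fusion, while the tetrasubstituted olefin is too hindered to react.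

Step 12
Reactants: 14 trans-decalin amide
Product: 15 1-(methoxymethoxy)-4-[(4aS,8aS)-2,5,5,8a-tetramethyl-3,4,4a,5,6,7,8,8a-octahydronaphthalen-1-yl]butan-2-one
Conditions: Bu3SnCH2OCH2OMe, n-BuLi, THF, −78 °C; then 14, −78 to 0 °C; then H2O
Reagents that add atoms: tributyl[(methoxymethoxy)methyl]stannane, CCCC[Sn](CCCC)(CCCC)COCOC
Why: Tin–lithium exchange gives the α-alkoxymethyllithium, which adds once to the tertiary amide because the tetrahedral lithium hemiaminal survives until work-up (ketone synthesis from an amide).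

**Side-chain fragment**

Step 13
Reactants: 16 ethyl 3-(furan-3-yl)-3-oxopropanoate
Product: 17 ethyl (3R)-3-(furan-3-yl)-3-hydroxypropanoate
Conditions: RuCl2[(S)-BINAP] (cat.), H2 (pressure), EtOH, 50 °C
Reagents that add atoms: none
Why: Noyori asymmetric hydrogenation of a β-keto ester, in which the ester chelates ruthenium and the (S)-BINAP ligand sets the carbinol stereocentre as R.

Step 14
Reactants: 17 hydroxy ester
Product: 18 ethyl (3R)-3-(furan-3-yl)-3-(methoxymethoxy)propanoate
Conditions: MOMCl, i-Pr2NEt, CH2Cl2, 0 °C to rt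
Reagents that add atoms: chloromethyl methyl ether, COCCl
Why: O-Alkylation of the alcohol by the chloromethyl ether under amine base (MOM protection) does not touch the stereocentre.

Step 15
Reactants: 18 MOM ester
Product: 19 (3R)-3-(furan-3-yl)-3-(methoxymethoxy)propan-1-ol
Conditions: LiAlH4, THF, 0 °C; then H2O
Reagents that add atoms: none
Why: LiAlH4 reduces the ester to the primary alcohol while the acetal and the furan are inert (hydride reduction).

Step 16
Reactants: 19 primary alcohol
Product: 20 3-[(1R)-3-iodo-1-(methoxymethoxy)propyl]furan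
Conditions: I2, PPh3, imidazole, CH2Cl2, 0 °C
Reagents that add atoms: iodine, II
Why: Appel-type iodination converts the primary alcohol by SN2 displacement of the oxyphosphonium group.

Step 17
Reactants: 20 iodide
Product: 21 [(3R)-3-(furan-3-yl)-3-(methoxymethoxy)propyl]triphenylphosphonium iodide
Conditions: PPh3, MeCN, 80 °C
Reagents that add atoms: triphenylphosphine, c1ccccc1P(c1ccccc1)c1ccccc1
Why: SN2 quaternisation of triphenylphosphine by the primary iodide gives the Wittig salt.

**Union and completion**

Step 18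
Reactants: 15 decalin α-alkoxy ketone; 21 phosphonium iodide
Product: 23 3-{(1R,3Z)-1-(methoxymethoxy)-4-[(methoxymethoxy)methyl]-6-[(4aS,8aS)-2,5,5,8a-tetramethyl-3,4,4a,5,6,7,8,8a-octahydronaphthalen-1-yl]hex-3-en-1-yl}furan, via phosphorus ylide 22 (not isolated)
Conditions: 21, KHMDS, THF, −78 °C; then 15, −78 to 0 °C
Reagents that add atoms: none
Why: Wittig olefination of an α-alkoxy ketone with a non-stabilised ylide under salt-free, low-temperature conditions is known to favour the trisubstituted olefin in which the alkoxymethyl group and the ylide-derived chain are cis, which is the required Z geometry, and the existing stereocentres are not touched.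

Step 19
Reactants: 23 furan
Product: 25 4-substituted 5-hydroxyfuran-2(5H)-one (γ-hydroxybutenolide; both lactol epimers), via furan endoperoxide 24 (not isolated)
Conditions: O2, hν (visible), rose bengal (cat.), i-Pr2NEt, CH2Cl2, −78 °C
Reagents that add atoms: dioxygen, O=O
Why: The electron-rich furan undergoes [4+2] cycloaddition with singlet oxygen faster than the hindered olefins undergo the ene reaction, and the hindered amine removes the less shielded bridgehead proton of the endoperoxide so that the carbonyl forms at the α-carbon remote from the side chain (furan photooxygenation to a γ-hydroxybutenolide), the lactol centre being removed in step 20.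

Step 20
Reactants: 25 γ-hydroxybutenolide
Product: 26 bis-MOM ether of the target
Conditions: NaBH4, EtOH, 0 °C; then aq. HCl to pH 3
Reagents that add atoms: none
Why: The lactol is in equilibrium with its open aldehyde carboxylate, which NaBH4 reduces to the hydroxy acid that relactonises on acidification to the butenolide (lactol reduction).

Step 21
Reactants: 26 bis-MOM ether
Product: 28 CNP0224983.2, via bis(bromomethyl) ether 27 (not isolated)
Conditions: Me2BBr, CH2Cl2, −78 °C; then THF/sat. aq. NaHCO3
Reagents that add atoms: none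
Why: Dimethylboron bromide cleaves the acetal C–O bonds of MOM ethers at low temperature and the bromomethyl ethers hydrolyse on work-up, conditions under which the butenolide, the allylic alcohol and the olefins should survive (acetal cleavage).

**Compound list**

1 | 2,2,6-trimethylcyclohexan-1-one (racemic) | CC1CCCC(C)(C)C1=O | starting material
2 | lithium 2,6,6-trimethylcyclohex-1-en-1-olate | [Li+].[O-]C1=C(C)CCCC1(C)C | intermediate
3 | prop-2-en-1-yl 2,6,6-trimethylcyclohex-1-en-1-yl carbonate | C=CCOC(=O)OC1=C(C)CCCC1(C)C | intermediate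
4 | (2R)-2,6,6-trimethyl-2-(prop-2-en-1-yl)cyclohexan-1-one | C=CC[C@@]1(C)CCCC(C)(C)C1=O | intermediate
5 | (1R)-1,3,3-trimethyl-2-methylidene-1-(prop-2-en-1-yl)cyclohexane | C=CC[C@@]1(C)CCCC(C)(C)C1=C | intermediate
6 | 3-[(1R)-1,3,3-trimethyl-2-methylidenecyclohexyl]propane-1,2-diol (both C-2 epimers) | OCC(O)C[C@@]1(C)CCCC(C)(C)C1=C | intermediate
7 | 2-[(1R)-1,3,3-trimethyl-2-methylidenecyclohexyl]acetaldehyde | O=CC[C@@]1(C)CCCC(C)(C)C1=C | intermediate
8 | 2-[(1S)-1,3,3-trimethyl-2-methylidenecyclohexyl]prop-2-enal | C=C(C=O)[C@@]1(C)CCCC(C)(C)C1=C | intermediate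
9 | 3-[(1S)-1,3,3-trimethyl-2-methylidenecyclohexyl]but-3-en-2-ol (both C-2 epimers) | C=C(C(C)O)[C@@]1(C)CCCC(C)(C)C1=C | intermediate
10 | 3-[(1S)-1,3,3-trimethyl-2-methylidenecyclohexyl]but-3-en-2-one | C=C(C(C)=O)[C@@]1(C)CCCC(C)(C)C1=C | intermediate
11 | 3-methyl-2-[(1S)-1,3,3-trimethyl-2-methylidenecyclohexyl]hexa-1,5-dien-3-ol (both C-3 epimers) | C=CCC(C)(O)C(=C)[C@@]1(C)CCCC(C)(C)C1=C | intermediate
12 | (8aS)-2,5,5,8a-tetramethyl-1-methylidene-1,2,3,5,6,7,8,8a-octahydronaphthalen-2-ol (both C-2 epimers) | CC1(O)C(=C)[C@@]2(C)CCCC(C)(C)C2=CC1 | intermediate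
13 | N,N-dimethyl-3-[(8aR)-2,5,5,8a-tetramethyl-3,5,6,7,8,8a-hexahydronaphthalen-1-yl]propanamide | CC1=C(CCC(=O)N(C)C)[C@@]2(C)CCCC(C)(C)C2=CC1 | intermediate
14 | N,N-dimethyl-3-[(4aS,8aS)-2,5,5,8a-tetramethyl-3,4,4a,5,6,7,8,8a-octahydronaphthalen-1-yl]propanamide | CC1=C(CCC(=O)N(C)C)[C@@]2(C)CCCC(C)(C)[C@@H]2CC1 | intermediate
15 | 1-(methoxymethoxy)-4-[(4aS,8aS)-2,5,5,8a-tetramethyl-3,4,4a,5,6,7,8,8a-octahydronaphthalen-1-yl]butan-2-one | CC1=C(CCC(=O)COCOC)[C@@]2(C)CCCC(C)(C)[C@@H]2CC1 | intermediate
16 | ethyl 3-(furan-3-yl)-3-oxopropanoate | CCOC(=O)CC(=O)c1ccoc1 | starting material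
17 | ethyl (3R)-3-(furan-3-yl)-3-hydroxypropanoate | CCOC(=O)C[C@@H](O)c1ccoc1 | intermediate
18 | ethyl (3R)-3-(furan-3-yl)-3-(methoxymethoxy)propanoate | CCOC(=O)C[C@@H](OCOC)c1ccoc1 | intermediate
19 | (3R)-3-(furan-3-yl)-3-(methoxymethoxy)propan-1-ol | OCC[C@@H](OCOC)c1ccoc1 | intermediate
20 | 3-[(1R)-3-iodo-1-(methoxymethoxy)propyl]furan | ICC[C@@H](OCOC)c1ccoc1 | intermediate
21 | [(3R)-3-(furan-3-yl)-3-(methoxymethoxy)propyl]triphenylphosphonium iodide | c1ccccc1[P+](c1ccccc1)(c1ccccc1)CC[C@@H](OCOC)c1ccoc1.[I-] | intermediate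
22 | [(3R)-3-(furan-3-yl)-3-(methoxymethoxy)propylidene]triphenylphosphorane | c1ccccc1P(c1ccccc1)(c1ccccc1)=CC[C@@H](OCOC)c1ccoc1 | intermediate
23 | 3-{(1R,3Z)-1-(methoxymethoxy)-4-[(methoxymethoxy)methyl]-6-[(4aS,8aS)-2,5,5,8a-tetramethyl-3,4,4a,5,6,7,8,8a-octahydronaphthalen-1-yl]hex-3-en-1-yl}furan | CC1=C(CC/C(COCOC)=C/C[C@@H](OCOC)c3ccoc3)[C@@]2(C)CCCC(C)(C)[C@@H]2CC1 | intermediate
24 | 2,5-endoperoxide of 23 (5-substituted 2,3,7-trioxabicyclo[2.2.1]hept-5-ene, mixture of isomers) | CC1=C(CC/C(COCOC)=C/C[C@@H](OCOC)C3=CC4OOC3O4)[C@@]2(C)CCCC(C)(C)[C@@H]2CC1 | intermediate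
25 | 5-hydroxy-4-{(1R,3Z)-1-(methoxymethoxy)-4-[(methoxymethoxy)methyl]-6-[(4aS,8aS)-2,5,5,8a-tetramethyl-3,4,4a,5,6,7,8,8a-octahydronaphthalen-1-yl]hex-3-en-1-yl}furan-2(5H)-one (both lactol epimers) | CC1=C(CC/C(COCOC)=C/C[C@@H](OCOC)C3=CC(=O)OC3O)[C@@]2(C)CCCC(C)(C)[C@@H]2CC1 | intermediate
26 | 4-{(1R,3Z)-1-(methoxymethoxy)-4-[(methoxymethoxy)methyl]-6-[(4aS,8aS)-2,5,5,8a-tetramethyl-3,4,4a,5,6,7,8,8a-octahydronaphthalen-1-yl]hex-3-en-1-yl}furan-2(5H)-one | CC1=C(CC/C(COCOC)=C/C[C@@H](OCOC)C3=CC(=O)OC3)[C@@]2(C)CCCC(C)(C)[C@@H]2CC1 | intermediate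
27 | 4-{(1R,3Z)-1-(bromomethoxy)-4-[(bromomethoxy)methyl]-6-[(4aS,8aS)-2,5,5,8a-tetramethyl-3,4,4a,5,6,7,8,8a-octahydronaphthalen-1-yl]hex-3-en-1-yl}furan-2(5H)-one | CC1=C(CC/C(COCBr)=C/C[C@@H](OCBr)C3=CC(=O)OC3)[C@@]2(C)CCCC(C)(C)[C@@H]2CC1 | intermediate
28 | 4-{(1R,3Z)-1-hydroxy-4-(hydroxymethyl)-6-[(4aS,8aS)-2,5,5,8a-tetramethyl-3,4,4a,5,6,7,8,8a-octahydronaphthalen-1-yl]hex-3-en-1-yl}furan-2(5H)-one (CNP0224983.2) | CC1=C(CC/C(=C/C[C@@H](O)C3=CC(=O)OC3)CO)[C@@]2(C)CCCC(C)(C)[C@@H]2CC1 | target

**Step count and risks**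

Total step count: 21. Longest linear sequence: 16 steps (steps 1–12, then 18–21).

Steps most likely to fail:

Step 9. The ring closure may stall because the methylidene carbon is shielded by two quaternary neighbours, leaving catalyst decomposition and intermolecular metathesis of the vinyl group as the dominant processes. Fallback: close ring B at the ketone stage by a Barbier cyclisation and make the olefin by dehydration. It sets out from 4. Ozonolysis (O3, CH2Cl2, −78 °C; Me2S) would give the keto aldehyde F1, and amine-catalysed α-methylenation with formaldehyde the keto enal F2. Vinylmagnesium bromide at −78 °C (the hindered ring ketone does not react) would give the dienol F3, which is silylated (TBSCl, imidazole) to the silyl ether F4. Hydroboration of the monosubstituted vinyl group with 9-BBN and oxidative work-up would give the primary alcohol F5, and iodination (I2, PPh3, imidazole) the iodide F6. SmI2/HMPA would then add the primary organosamarium to the ring ketone and close ring B, giving the bicyclic tertiary alcohol F7. Dehydration with Martin sulfurane, possible only towards C-6, would give the ring-fusion olefin F8; desilylation with TBAF the allylic alcohol F9; and Dess–Martin oxidation the enone F10. MeMgBr/CeCl3 then gives 12, where the route continues with step 10.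

Step 19. Ene oxidation of the tetrasubstituted ring-B olefin or of the side-chain olefin by singlet oxygen may compete with the furan cycloaddition. Fallback: make the butenolide without an oxidant for C=C bonds. It sets out from 23. Sterically controlled C–H borylation at the unhindered α-position of the furan ([Ir(OMe)(cod)]2, 4,4'-di-tert-butyl-2,2'-bipyridine, B2pin2, THF) would give the furyl boronate F11. Oxidation with NaBO3 in THF/H2O would give the 2-hydroxyfuran F12 (not isolated), whose Et3N-mediated tautomerisation gives 26 directly; step 20 is skipped and the route continues with step 21.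

Step 4. Chemoselectivity between the two olefins may be lost, with dihydroxylation and cleavage also occurring at the ring methylidene. Fallback: unmask the two-carbon aldehyde before the methylenation. It sets out from 4. Ozonolysis to the keto aldehyde F1 and acetalisation (HC(OMe)3, TsOH, MeOH) would give the keto acetal F13, Tebbe methylenation the methylidene acetal F14, and mild aqueous acid (oxalic acid, THF/H2O) releases 7, where the route continues with step 5.

Further compounds
F1 | step 9 | 2-[(1R)-1,3,3-trimethyl-2-oxocyclohexyl]acetaldehyde | O=CC[C@@]1(C)CCCC(C)(C)C1=O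
F2 | step 9 | 2-[(1R)-1,3,3-trimethyl-2-oxocyclohexyl]prop-2-enal | C=C(C=O)[C@@]1(C)CCCC(C)(C)C1=O
F3 | step 9 | (2R)-2-(3-hydroxypenta-1,4-dien-2-yl)-2,6,6-trimethylcyclohexan-1-one (both carbinol epimers) | C=CC(O)C(=C)[C@@]1(C)CCCC(C)(C)C1=O
F4 | step 9 | (2R)-2-{3-[(tert-butyldimethylsilyl)oxy]penta-1,4-dien-2-yl}-2,6,6-trimethylcyclohexan-1-one | C=CC(O[Si](C)(C)C(C)(C)C)C(=C)[C@@]1(C)CCCC(C)(C)C1=O
F5 | step 9 | (2R)-2-{3-[(tert-butyldimethylsilyl)oxy]-5-hydroxypent-1-en-2-yl}-2,6,6-trimethylcyclohexan-1-one | OCCC(O[Si](C)(C)C(C)(C)C)C(=C)[C@@]1(C)CCCC(C)(C)C1=O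
F6 | step 9 | (2R)-2-{3-[(tert-butyldimethylsilyl)oxy]-5-iodopent-1-en-2-yl}-2,6,6-trimethylcyclohexan-1-one | ICCC(O[Si](C)(C)C(C)(C)C)C(=C)[C@@]1(C)CCCC(C)(C)C1=O
F7 | step 9 | (8aR)-2-[(tert-butyldimethylsilyl)oxy]-5,5,8a-trimethyl-1-methylidenedecahydronaphthalen-4a-ol (mixture at C-2 and C-4a) | CC(C)(C)[Si](C)(C)OC1C(=C)[C@@]2(C)CCCC(C)(C)C2(O)CC1
F8 | step 9 | tert-butyldimethyl{[(8aS)-5,5,8a-trimethyl-1-methylidene-1,2,3,5,6,7,8,8a-octahydronaphthalen-2-yl]oxy}silane | CC(C)(C)[Si](C)(C)OC1C(=C)[C@@]2(C)CCCC(C)(C)C2=CC1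
F9 | step 9 | (8aS)-5,5,8a-trimethyl-1-methylidene-1,2,3,5,6,7,8,8a-octahydronaphthalen-2-ol | OC1C(=C)[C@@]2(C)CCCC(C)(C)C2=CC1
F10 | step 9 | (8aS)-5,5,8a-trimethyl-1-methylidene-3,5,6,7,8,8a-hexahydronaphthalen-2(1H)-one | O=C1C(=C)[C@@]2(C)CCCC(C)(C)C2=CC1
F11 | step 19 | 2-(4-{(1R,3Z)-1-(methoxymethoxy)-4-[(methoxymethoxy)methyl]-6-[(4aS,8aS)-2,5,5,8a-tetramethyl-3,4,4a,5,6,7,8,8a-octahydronaphthalen-1-yl]hex-3-en-1-yl}furan-2-yl)-4,4,5,5-tetramethyl-1,3,2-dioxaborolane | CC1=C(CC/C(COCOC)=C/C[C@@H](OCOC)c3coc(B4OC(C)(C)C(C)(C)O4)c3)[C@@]2(C)CCCC(C)(C)[C@@H]2CC1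
F12 | step 19 | 4-{(1R,3Z)-1-(methoxymethoxy)-4-[(methoxymethoxy)methyl]-6-[(4aS,8aS)-2,5,5,8a-tetramethyl-3,4,4a,5,6,7,8,8a-octahydronaphthalen-1-yl]hex-3-en-1-yl}furan-2-ol | CC1=C(CC/C(COCOC)=C/C[C@@H](OCOC)c3coc(O)c3)[C@@]2(C)CCCC(C)(C)[C@@H]2CC1
F13 | step 4 | (2R)-2-(2,2-dimethoxyethyl)-2,6,6-trimethylcyclohexan-1-one | COC(OC)C[C@@]1(C)CCCC(C)(C)C1=O
F14 | step 4 | (1R)-1-(2,2-dimethoxyethyl)-1,3,3-trimethyl-2-methylidenecyclohexane | COC(OC)C[C@@]1(C)CCCC(C)(C)C1=C
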